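A direct plan would grow the molecule from the catechol end: a benzyl-protected aryl glycidol A1 would be annulated with 4-fluoro-3-hydroxybenzaldehyde A2 to the benzodioxane aldehyde A3, and the same homologation, epoxidation and annulation would be repeated on A3 to reach the pentacyclic aldehyde A4, followed by debenzylation and side-chain extension.
Its weakest operation would be the annulation itself, needed twice: opening of the aryl epoxide by the phenol with retention at the benzylic carbon, then SNAr closure. Retention at an ionising benzylic centre lacks firm precedent, so the trans relation and optical purity of each dioxane would depend on ion-pair behaviour, and the primary alkoxide could close a seven-membered ring instead.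
The second weakness would be the three separate two-carbon extensions of aryl aldehydes (twice ylide addition plus acetal hydrolysis, once olefination plus hydride reduction): six operations that add no ring and no stereocentre, around epoxidations whose facial sense would still have to be proven.
The third would be the endgame on the most precious material: hydrogenolysis of benzyl ethers beside an aryl aldehyde and two benzylic aryl ethers, then olefination and a large excess of aluminium hydride on the unprotected catechol tetraol.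

Plan of the new route
The retrosynthesis cuts, in each dioxane, the aryl C–O bond meta to the ring's carbon substituent (aryl–O–C-3) and the C-2–C-3 bond, then the two O–CH2 bonds of the glycolyl units; all three arenes come from benzaldehydes.
The feature that allows this: ring B is both the aryl group on C-3 of dioxane 2 and the benzo ring of dioxane 1, and in both dioxanes C-2 (on the oxygen para to the ring's carbon substituent) and C-3 (benzylic, on the meta oxygen) form a glycolate-aldol pair. 3-Bromo-4-hydroxybenzaldehyde 1, O-alkylated with a glycolyl imide, can therefore be the aldehyde in one aldol and the enolate in the next, and its bromine marks the meta C–O bond still to be made.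
Rings A, B and C are first joined into an open chain carrying all four stereocentres (step 5); neither dioxane exists until step 9, where both close together by C–O coupling without touching a stereocentre.
The weak steps do not arise: no epoxide is opened (regiochemistry lies in the Br/OH pattern of 1, configuration in two enantiomeric auxiliaries), the only two-carbon extension is made once on a commercial aldehyde, there is no hydrogenolysis, and the last step is a desilylation.

Key step: step 5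

Remarks: ring A carries the three-carbon chain, ring B is the central arene, ring C the catechol; dioxane 2 is fused to ring A, dioxane 1 to ring B; C-2 bears CH2OH and C-3 the aryl group, as in the name of the target. Both enantiomers of 4-benzyl-3-(chloroacetyl)oxazolidin-2-one are assumed to be commercial (each is otherwise one N-acylation from the parent oxazolidinone).

Step 1
Reactants: 1 3-bromo-4-hydroxybenzaldehyde
Product: 2 methyl (E)-3-(3-bromo-4-hydroxyphenyl)prop-2-enoate
Conditions: Ph3P=CHCO2Me (1.3 equiv), toluene, 80 °C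
Reagents that add atoms: methyl (triphenylphosphoranylidene)acetate, COC(=O)C=P(c1ccccc1)(c1ccccc1)c1ccccc1
Why: Wittig reaction of a stabilised ylide should give the E-enoate selectively and tolerates the free phenol, so the single two-carbon extension of the route is made on the cheapest material.

Step 2
Reactants: 2 methyl (E)-3-(3-bromo-4-hydroxyphenyl)prop-2-enoate; 3 (4S)-4-benzyl-3-(chloroacetyl)oxazolidin-2-one
Product: 4 methyl (E)-3-[3-bromo-4-[2-[(4S)-4-benzyl-2-oxooxazolidin-3-yl]-2-oxoethoxy]phenyl]prop-2-enoate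
Conditions: K2CO3 (1.5 equiv), acetone, 50 °C
Reagents that add atoms: none
Why: Williamson ether synthesis, in which the weakly basic phenoxide should displace chloride at the sp3 carbon of the α-halo imide faster than it attacks the imide carbonyl, giving the aryloxyacetyl (glycolyl) imide that is the enolate precursor for dioxane 2 without touching the auxiliary stereocentre.

Step 3
Reactants: 1 3-bromo-4-hydroxybenzaldehyde; 5 (4R)-4-benzyl-3-(chloroacetyl)oxazolidin-2-one
Product: 6 3-bromo-4-[2-[(4R)-4-benzyl-2-oxooxazolidin-3-yl]-2-oxoethoxy]benzaldehyde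
Conditions: K2CO3 (1.5 equiv), acetone, 50 °C
Reagents that add atoms: none
Why: The same Williamson ether synthesis, the aldehyde being inert to carbonate, gives the ring-B component that holds a formyl group (acceptor) and a glycolyl imide with the enantiomeric auxiliary (later donor).

Step 4
Reactants: 7 3,4-dihydroxybenzaldehyde
Product: 8 3,4-bis(triisopropylsilyloxy)benzaldehyde
Conditions: iPr3SiOTf (2.3 equiv), 2,6-lutidine (3 equiv), CH2Cl2, 0 °C to rt
Reagents that add atoms: triisopropylsilyl trifluoromethanesulfonate, CC(C)[Si](OS(=O)(=O)C(F)(F)F)(C(C)C)C(C)C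
Why: Silylation of both phenols with the silyl triflate gives a catechol protection that should tolerate boron enolates, hydrides and carbonate bases and leave with fluoride in the last step.

Step 5
Reactants: 4 methyl (E)-3-[3-bromo-4-[2-[(4S)-4-benzyl-2-oxooxazolidin-3-yl]-2-oxoethoxy]phenyl]prop-2-enoate; 6 3-bromo-4-[2-[(4R)-4-benzyl-2-oxooxazolidin-3-yl]-2-oxoethoxy]benzaldehyde; 8 3,4-bis(triisopropylsilyloxy)benzaldehyde
Product: 10 methyl (E)-3-[3-bromo-4-[[(2S,3R)-1-[(4S)-4-benzyl-2-oxooxazolidin-3-yl]-3-[3-bromo-4-[[(2R,3S)-1-[(4R)-4-benzyl-2-oxooxazolidin-3-yl]-3-[3,4-bis(triisopropylsilyloxy)phenyl]-3-hydroxy-1-oxopropan-2-yl]oxy]phenyl]-3-hydroxy-1-oxopropan-2-yl]oxy]phenyl]prop-2-enoate, via dibutylboron mono-aldolate 9 (not isolated)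
Conditions: 4, Bu2BOTf (1.05 equiv), iPr2NEt (1.2 equiv), CH2Cl2, 0 °C; 6 (0.95 equiv), −78 to 0 °C; then Bu2BOTf (1.2 equiv), iPr2NEt (1.4 equiv), 0 °C; 8 (1.3 equiv), −78 to 0 °C; pH 7 buffer, MeOH, 30% H2O2, 0 °C
Reagents that add atoms: none
Why: Bu2BOTf/iPr2NEt convert imide 4 into its Z-boron enolate, which adds to the formyl group of 6 through a chair Zimmerman–Traxler transition state to give boron aldolate 9; a second charge of the same reagents enolises the only CH2 imide left (the glycolyl group on ring B), and that enolate adds to aldehyde 8 in the same way. The closest known reaction type is the Evans syn-aldol of aryloxyacetyl (glycolyl) oxazolidinones with aryl aldehydes, here run twice in one flask on a component that is acceptor first and donor second. No ring is closed: the step forms the two C-2–C-3 bonds of the future dioxanes and joins rings A, B and C into one chain. Each syn pair is set by its own auxiliary: the (S)-benzyl group of the ring-A imide directs the aldehyde to one enolate face and gives the (2S,3R) adduct (the later (2R,3R) dioxane 2), the (R)-auxiliary on ring B gives the mirror-image (2R,3S) pair (the later (2S,3S) dioxane 1), and the syn relation in both follows from the Z-enolate in the chair transition state. The step needs 6 to react as acceptor only and then as donor only; this should be secured because no free boron triflate is left when 6 is added, because 6 cannot serve as donor first (it carries the aldehyde), and because in 9 the first imide is tied up as a boron chelate whose tertiary α-hydrogen is shielded by allylic strain. The two pairs are separated by ring B, so the second addition should be under pure reagent control.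

Step 6
Reactants: 10 methyl (E)-3-[3-bromo-4-[[(2S,3R)-1-[(4S)-4-benzyl-2-oxooxazolidin-3-yl]-3-[3-bromo-4-[[(2R,3S)-1-[(4R)-4-benzyl-2-oxooxazolidin-3-yl]-3-[3,4-bis(triisopropylsilyloxy)phenyl]-3-hydroxy-1-oxopropan-2-yl]oxy]phenyl]-3-hydroxy-1-oxopropan-2-yl]oxy]phenyl]prop-2-enoate
Product: 11 methyl (E)-3-[3-bromo-4-[[(1R,2R)-1-[3-bromo-4-[[(1S,2S)-1-[3,4-bis(triisopropylsilyloxy)phenyl]-1,3-dihydroxypropan-2-yl]oxy]phenyl]-1,3-dihydroxypropan-2-yl]oxy]phenyl]prop-2-enoate
Conditions: NaBH4 (8 equiv), THF/H2O (4:1), 0 °C to rt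
Reagents that add atoms: none
Why: Reductive cleavage of the two N-acyloxazolidinones by borohydride (hydride attack on the exocyclic imide carbonyl) should give the primary alcohols and return both auxiliaries while the enoate, the aryl bromides and the aryl silyl ethers stay; no stereocentre is touched (the descriptors at the aryloxy carbons change only through CIP priorities).

Step 7
Reactants: 11 methyl (E)-3-[3-bromo-4-[[(1R,2R)-1-[3-bromo-4-[[(1S,2S)-1-[3,4-bis(triisopropylsilyloxy)phenyl]-1,3-dihydroxypropan-2-yl]oxy]phenyl]-1,3-dihydroxypropan-2-yl]oxy]phenyl]prop-2-enoate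
Product: 12 (1R,2R)-1-[3-bromo-4-[[(1S,2S)-1-[3,4-bis(triisopropylsilyloxy)phenyl]-1,3-dihydroxypropan-2-yl]oxy]phenyl]-2-[2-bromo-4-[(E)-3-hydroxyprop-1-enyl]phenoxy]propane-1,3-diol
Conditions: iBu2AlH (10 equiv), THF, −78 to 0 °C; aq. KNaC4H4O6 work-up
Reagents that add atoms: none
Why: 1,2-Reduction of the enoate by DIBAL-H should give the E-allylic alcohol, and doing it before ring closure removes the acceptor group para to the ring-A ether oxygen, which could otherwise invite a Smiles rearrangement or transesterification under the basic coupling conditions.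

Step 8
Reactants: 12 (1R,2R)-1-[3-bromo-4-[[(1S,2S)-1-[3,4-bis(triisopropylsilyloxy)phenyl]-1,3-dihydroxypropan-2-yl]oxy]phenyl]-2-[2-bromo-4-[(E)-3-hydroxyprop-1-enyl]phenoxy]propane-1,3-diol
Product: 13 (1R,2R)-1-[3-bromo-4-[[(1S,2S)-1-[3,4-bis(triisopropylsilyloxy)phenyl]-1-hydroxy-3-(triisopropylsilyloxy)propan-2-yl]oxy]phenyl]-2-[2-bromo-4-[(E)-3-(triisopropylsilyloxy)prop-1-enyl]phenoxy]-3-(triisopropylsilyloxy)propan-1-ol
Conditions: iPr3SiCl (3.6 equiv), imidazole (8 equiv), DMF, 0 °C to rt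
Reagents that add atoms: chlorotriisopropylsilane, CC(C)[Si](Cl)(C(C)C)C(C)C
Why: Selective silylation, in which the bulky chlorosilane should react with the three primary hydroxyls and leave the two hindered secondary benzylic hydroxyls free, so that in step 9 only six-membered closure is possible.

Step 9
Reactants: 13 (1R,2R)-1-[3-bromo-4-[[(1S,2S)-1-[3,4-bis(triisopropylsilyloxy)phenyl]-1-hydroxy-3-(triisopropylsilyloxy)propan-2-yl]oxy]phenyl]-2-[2-bromo-4-[(E)-3-(triisopropylsilyloxy)prop-1-enyl]phenoxy]-3-(triisopropylsilyloxy)propan-1-ol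
Product: 16 triisopropyl[[(E)-3-[(2R,3R)-3-[(2S,3S)-3-[3,4-bis(triisopropylsilyloxy)phenyl]-2-[(triisopropylsilyloxy)methyl]-2,3-dihydro-1,4-benzodioxin-6-yl]-2-[(triisopropylsilyloxy)methyl]-2,3-dihydro-1,4-benzodioxin-6-yl]prop-2-enyl]oxy]silane, via ring-A-closed monobromide 14 (not isolated), via ring-B-closed monobromide 15 (not isolated)
Conditions: CuI (20 mol%), 3,4,7,8-tetramethyl-1,10-phenanthroline (40 mol%), Cs2CO3 (4 equiv), toluene (0.02 M), 110 °C, argon
Reagents that add atoms: none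
Why: Double intramolecular Ullmann-type C–O coupling at monovalent copper, in which each benzylic alkoxide is arylated by the bromide ortho to its neighbouring ether oxygen (precedent: copper-catalysed cyclisation of 2-(2-bromophenoxy)alkanols to 1,4-benzodioxanes), should close both dioxanes as six-membered rings; no bond to C-2 or C-3 is broken, so the two threo pairs become the trans (2R,3R) and (2S,3S) rings with retention, and the oxygen meta to each ring's carbon substituent ends on the benzylic carbon by construction.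

Step 10
Reactants: 16 triisopropyl[[(E)-3-[(2R,3R)-3-[(2S,3S)-3-[3,4-bis(triisopropylsilyloxy)phenyl]-2-[(triisopropylsilyloxy)methyl]-2,3-dihydro-1,4-benzodioxin-6-yl]-2-[(triisopropylsilyloxy)methyl]-2,3-dihydro-1,4-benzodioxin-6-yl]prop-2-enyl]oxy]silane
Product: 17 (E)-3-[(2R,3R)-3-[(2S,3S)-3-(3,4-dihydroxyphenyl)-2-(hydroxymethyl)-2,3-dihydro-1,4-benzodioxin-6-yl]-2-(hydroxymethyl)-2,3-dihydro-1,4-benzodioxin-6-yl]prop-2-en-1-ol (CNP0234042.2)
Conditions: Bu4NF (7 equiv), AcOH (7 equiv), THF, 0 °C to rt, argon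
Reagents that add atoms: none
Why: Fluoride-mediated cleavage of all five silyl ethers (Si–F bond formation), buffered with acetic acid and run under argon so that the catechol is not oxidised and the allylic alcohol is not ionised, should release the target without involving any stereocentre.

Compound list
1 | 3-bromo-4-hydroxybenzaldehyde | O=Cc1ccc(O)c(Br)c1 | starting material
2 | methyl (E)-3-(3-bromo-4-hydroxyphenyl)prop-2-enoate | COC(=O)/C=C/c1ccc(O)c(Br)c1 | intermediate
3 | (4S)-4-benzyl-3-(chloroacetyl)oxazolidin-2-one | O=C(CCl)N1[C@@H](Cc2ccccc2)COC1=O | starting material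
4 | methyl (E)-3-[3-bromo-4-[2-[(4S)-4-benzyl-2-oxooxazolidin-3-yl]-2-oxoethoxy]phenyl]prop-2-enoate | COC(=O)/C=C/c1ccc(OCC(=O)N2[C@@H](Cc3ccccc3)COC2=O)c(Br)c1 | intermediate
5 | (4R)-4-benzyl-3-(chloroacetyl)oxazolidin-2-one | O=C(CCl)N1[C@H](Cc2ccccc2)COC1=O | starting material
6 | 3-bromo-4-[2-[(4R)-4-benzyl-2-oxooxazolidin-3-yl]-2-oxoethoxy]benzaldehyde | O=Cc1ccc(OCC(=O)N2[C@H](Cc3ccccc3)COC2=O)c(Br)c1 | intermediate
7 | 3,4-dihydroxybenzaldehyde | O=Cc1ccc(O)c(O)c1 | starting material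
8 | 3,4-bis(triisopropylsilyloxy)benzaldehyde | O=Cc1ccc(O[Si](C(C)C)(C(C)C)C(C)C)c(O[Si](C(C)C)(C(C)C)C(C)C)c1 | intermediate
9 | methyl (E)-3-[3-bromo-4-[[(2S,3R)-1-[(4S)-4-benzyl-2-oxooxazolidin-3-yl]-3-[3-bromo-4-[2-[(4R)-4-benzyl-2-oxooxazolidin-3-yl]-2-oxoethoxy]phenyl]-3-(dibutylboranyloxy)-1-oxopropan-2-yl]oxy]phenyl]prop-2-enoate (boron aldolate of the mono-adduct) | COC(=O)/C=C/c1ccc(O[C@H](C(=O)N2[C@@H](Cc3ccccc3)COC2=O)[C@H](OB(CCCC)CCCC)c2ccc(OCC(=O)N3[C@H](Cc4ccccc4)COC3=O)c(Br)c2)c(Br)c1 | intermediate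
10 | methyl (E)-3-[3-bromo-4-[[(2S,3R)-1-[(4S)-4-benzyl-2-oxooxazolidin-3-yl]-3-[3-bromo-4-[[(2R,3S)-1-[(4R)-4-benzyl-2-oxooxazolidin-3-yl]-3-[3,4-bis(triisopropylsilyloxy)phenyl]-3-hydroxy-1-oxopropan-2-yl]oxy]phenyl]-3-hydroxy-1-oxopropan-2-yl]oxy]phenyl]prop-2-enoate | COC(=O)/C=C/c1ccc(O[C@H](C(=O)N2[C@@H](Cc3ccccc3)COC2=O)[C@H](O)c2ccc(O[C@@H](C(=O)N3[C@H](Cc4ccccc4)COC3=O)[C@@H](O)c3ccc(O[Si](C(C)C)(C(C)C)C(C)C)c(O[Si](C(C)C)(C(C)C)C(C)C)c3)c(Br)c2)c(Br)c1 | intermediate
11 | methyl (E)-3-[3-bromo-4-[[(1R,2R)-1-[3-bromo-4-[[(1S,2S)-1-[3,4-bis(triisopropylsilyloxy)phenyl]-1,3-dihydroxypropan-2-yl]oxy]phenyl]-1,3-dihydroxypropan-2-yl]oxy]phenyl]prop-2-enoate | COC(=O)/C=C/c1ccc(O[C@H](CO)[C@H](O)c2ccc(O[C@@H](CO)[C@@H](O)c3ccc(O[Si](C(C)C)(C(C)C)C(C)C)c(O[Si](C(C)C)(C(C)C)C(C)C)c3)c(Br)c2)c(Br)c1 | intermediate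
12 | (1R,2R)-1-[3-bromo-4-[[(1S,2S)-1-[3,4-bis(triisopropylsilyloxy)phenyl]-1,3-dihydroxypropan-2-yl]oxy]phenyl]-2-[2-bromo-4-[(E)-3-hydroxyprop-1-enyl]phenoxy]propane-1,3-diol | OC/C=C/c1ccc(O[C@H](CO)[C@H](O)c2ccc(O[C@@H](CO)[C@@H](O)c3ccc(O[Si](C(C)C)(C(C)C)C(C)C)c(O[Si](C(C)C)(C(C)C)C(C)C)c3)c(Br)c2)c(Br)c1 | intermediate
13 | (1R,2R)-1-[3-bromo-4-[[(1S,2S)-1-[3,4-bis(triisopropylsilyloxy)phenyl]-1-hydroxy-3-(triisopropylsilyloxy)propan-2-yl]oxy]phenyl]-2-[2-bromo-4-[(E)-3-(triisopropylsilyloxy)prop-1-enyl]phenoxy]-3-(triisopropylsilyloxy)propan-1-ol | CC(C)[Si](OC/C=C/c1ccc(O[C@H](CO[Si](C(C)C)(C(C)C)C(C)C)[C@H](O)c2ccc(O[C@@H](CO[Si](C(C)C)(C(C)C)C(C)C)[C@@H](O)c3ccc(O[Si](C(C)C)(C(C)C)C(C)C)c(O[Si](C(C)C)(C(C)C)C(C)C)c3)c(Br)c2)c(Br)c1)(C(C)C)C(C)C | intermediate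
14 | (1S,2S)-1-[3,4-bis(triisopropylsilyloxy)phenyl]-2-[2-bromo-4-[(2R,3R)-3-[(triisopropylsilyloxy)methyl]-7-[(E)-3-(triisopropylsilyloxy)prop-1-enyl]-2,3-dihydro-1,4-benzodioxin-2-yl]phenoxy]-3-(triisopropylsilyloxy)propan-1-ol (dioxane 2 closed, ring-B bromo alcohol still open) | CC(C)[Si](OC/C=C/c1ccc2c(c1)O[C@H](c1ccc(O[C@@H](CO[Si](C(C)C)(C(C)C)C(C)C)[C@@H](O)c3ccc(O[Si](C(C)C)(C(C)C)C(C)C)c(O[Si](C(C)C)(C(C)C)C(C)C)c3)c(Br)c1)[C@@H](CO[Si](C(C)C)(C(C)C)C(C)C)O2)(C(C)C)C(C)C | intermediate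
15 | (1R,2R)-1-[(2S,3S)-3-[3,4-bis(triisopropylsilyloxy)phenyl]-2-[(triisopropylsilyloxy)methyl]-2,3-dihydro-1,4-benzodioxin-6-yl]-2-[2-bromo-4-[(E)-3-(triisopropylsilyloxy)prop-1-enyl]phenoxy]-3-(triisopropylsilyloxy)propan-1-ol (dioxane 1 closed, ring-A bromo alcohol still open) | CC(C)[Si](OC/C=C/c1ccc(O[C@H](CO[Si](C(C)C)(C(C)C)C(C)C)[C@H](O)c2ccc3c(c2)O[C@@H](c2ccc(O[Si](C(C)C)(C(C)C)C(C)C)c(O[Si](C(C)C)(C(C)C)C(C)C)c2)[C@H](CO[Si](C(C)C)(C(C)C)C(C)C)O3)c(Br)c1)(C(C)C)C(C)C | intermediate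
16 | triisopropyl[[(E)-3-[(2R,3R)-3-[(2S,3S)-3-[3,4-bis(triisopropylsilyloxy)phenyl]-2-[(triisopropylsilyloxy)methyl]-2,3-dihydro-1,4-benzodioxin-6-yl]-2-[(triisopropylsilyloxy)methyl]-2,3-dihydro-1,4-benzodioxin-6-yl]prop-2-enyl]oxy]silane (pentakis(triisopropylsilyl) ether of the target) | CC(C)[Si](OC/C=C/c1ccc2c(c1)O[C@H](c1ccc3c(c1)O[C@@H](c1ccc(O[Si](C(C)C)(C(C)C)C(C)C)c(O[Si](C(C)C)(C(C)C)C(C)C)c1)[C@H](CO[Si](C(C)C)(C(C)C)C(C)C)O3)[C@@H](CO[Si](C(C)C)(C(C)C)C(C)C)O2)(C(C)C)C(C)C | intermediate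
17 | (E)-3-[(2R,3R)-3-[(2S,3S)-3-(3,4-dihydroxyphenyl)-2-(hydroxymethyl)-2,3-dihydro-1,4-benzodioxin-6-yl]-2-(hydroxymethyl)-2,3-dihydro-1,4-benzodioxin-6-yl]prop-2-en-1-ol (CNP0234042.2) | OC/C=C/c1ccc2c(c1)O[C@H](c1ccc3c(c1)O[C@@H](c1ccc(O)c(O)c1)[C@H](CO)O3)[C@@H](CO)O2 | target

Total step count: 10. Longest linear sequence: 8 steps (steps 1, 2, 5, 6, 7, 8, 9, 10); steps 3 and 4 are one-step side branches.

Steps most likely to fail

Step 5. The second enolisation in the same flask may be incomplete or unselective (enolate exchange, self-condensation of 6 through its own imide, or reversal of the boron aldolate), which would lead to mono-adducts and crossed products. The fallback sets out from 4 and 6: the first aldol addition would be run alone with oxidative work-up and the mono-adduct alcohol F1 isolated. Its hydroxyl would be silylated (Et3SiOTf, 2,6-lutidine, CH2Cl2, −78 °C) to the triethylsilyl ether F2, and the ring-B glycolyl imide of F2 would then be enolised (Bu2BOTf, iPr2NEt) and added to 8 to give the silyl-protected bis-adduct F3. Mild methanolysis (pyridinium tosylate, MeOH/CH2Cl2, rt) would remove the triethylsilyl group, and the route is rejoined at 10.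

Step 9. Coupling at the hindered benzylic alkoxides may be slow, with competing protodebromination, or a base-induced silyl shift from a primary oxygen may open the way to seven-membered closure. The fallback sets out from 13 and changes the bond that closes the rings. Both aryl bromides would be borylated (B2pin2, PdCl2(dppf), KOAc, dioxane, 85 °C) to the bis(pinacol boronate) F4, and F4 would be oxidised (NaBO3·4H2O, THF/H2O, rt) to the bis-phenol F5. Acid catalysis (TsOH cat., CH2Cl2, 0 °C) would then ionise each p-alkoxybenzylic alcohol and let the neighbouring phenol close the ring under thermodynamic control, which favours the trans dioxanes fixed by the untouched C-2 centres; the route is rejoined at 16.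

Step 6. The α-aryloxy aldolates may undergo retro-aldol cleavage, or the enoate may suffer conjugate reduction, under aqueous borohydride. The fallback sets out from 10: both auxiliaries would be exchanged for methoxide under chelation (MeMgBr/MeOH, i.e. MeOMgBr, CH2Cl2/MeOH, 0 °C) to give the triester F6. A single reduction of all three ester groups of F6 with iBu2AlH (THF, −78 to 0 °C) would then give the pentol directly, and the route is rejoined at 12, leaving out 11.

Further compounds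
F1 | step 5 | methyl (E)-3-[3-bromo-4-[[(2S,3R)-1-[(4S)-4-benzyl-2-oxooxazolidin-3-yl]-3-[3-bromo-4-[2-[(4R)-4-benzyl-2-oxooxazolidin-3-yl]-2-oxoethoxy]phenyl]-3-hydroxy-1-oxopropan-2-yl]oxy]phenyl]prop-2-enoate | COC(=O)/C=C/c1ccc(O[C@H](C(=O)N2[C@@H](Cc3ccccc3)COC2=O)[C@H](O)c2ccc(OCC(=O)N3[C@H](Cc4ccccc4)COC3=O)c(Br)c2)c(Br)c1
F2 | step 5 | methyl (E)-3-[3-bromo-4-[[(2S,3R)-1-[(4S)-4-benzyl-2-oxooxazolidin-3-yl]-3-[3-bromo-4-[2-[(4R)-4-benzyl-2-oxooxazolidin-3-yl]-2-oxoethoxy]phenyl]-1-oxo-3-(triethylsilyloxy)propan-2-yl]oxy]phenyl]prop-2-enoate | COC(=O)/C=C/c1ccc(O[C@H](C(=O)N2[C@@H](Cc3ccccc3)COC2=O)[C@H](O[Si](CC)(CC)CC)c2ccc(OCC(=O)N3[C@H](Cc4ccccc4)COC3=O)c(Br)c2)c(Br)c1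
F3 | step 5 | triethylsilyl ether of 10 at the hydroxyl of the ring-A/ring-B aldol unit | COC(=O)/C=C/c1ccc(O[C@H](C(=O)N2[C@@H](Cc3ccccc3)COC2=O)[C@H](O[Si](CC)(CC)CC)c2ccc(O[C@@H](C(=O)N3[C@H](Cc4ccccc4)COC3=O)[C@@H](O)c3ccc(O[Si](C(C)C)(C(C)C)C(C)C)c(O[Si](C(C)C)(C(C)C)C(C)C)c3)c(Br)c2)c(Br)c1
F4 | step 9 | analogue of 13 in which both bromine atoms are replaced by 4,4,5,5-tetramethyl-1,3,2-dioxaborolan-2-yl groups | CC(C)[Si](OC/C=C/c1ccc(O[C@H](CO[Si](C(C)C)(C(C)C)C(C)C)[C@H](O)c2ccc(O[C@@H](CO[Si](C(C)C)(C(C)C)C(C)C)[C@@H](O)c3ccc(O[Si](C(C)C)(C(C)C)C(C)C)c(O[Si](C(C)C)(C(C)C)C(C)C)c3)c(B3OC(C)(C)C(C)(C)O3)c2)c(B2OC(C)(C)C(C)(C)O2)c1)(C(C)C)C(C)C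
F5 | step 9 | analogue of 13 in which both bromine atoms are replaced by hydroxyl groups | CC(C)[Si](OC/C=C/c1ccc(O[C@H](CO[Si](C(C)C)(C(C)C)C(C)C)[C@H](O)c2ccc(O[C@@H](CO[Si](C(C)C)(C(C)C)C(C)C)[C@@H](O)c3ccc(O[Si](C(C)C)(C(C)C)C(C)C)c(O[Si](C(C)C)(C(C)C)C(C)C)c3)c(O)c2)c(O)c1)(C(C)C)C(C)C
F6 | step 6 | methyl (2S,3R)-3-[3-bromo-4-[[(2R,3S)-3-[3,4-bis(triisopropylsilyloxy)phenyl]-3-hydroxy-1-methoxy-1-oxopropan-2-yl]oxy]phenyl]-2-[2-bromo-4-[(E)-3-methoxy-3-oxoprop-1-enyl]phenoxy]-3-hydroxypropanoate | COC(=O)/C=C/c1ccc(O[C@H](C(=O)OC)[C@H](O)c2ccc(O[C@@H](C(=O)OC)[C@@H](O)c3ccc(O[Si](C(C)C)(C(C)C)C(C)C)c(O[Si](C(C)C)(C(C)C)C(C)C)c3)c(Br)c2)c(Br)c1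
A1 | direct plan | [(2S,3S)-3-[3,4-bis(benzyloxy)phenyl]oxiran-2-yl]methanol | OC[C@@H]1O[C@H]1c1ccc(OCc2ccccc2)c(OCc2ccccc2)c1
A2 | direct plan | 4-fluoro-3-hydroxybenzaldehyde | O=Cc1ccc(F)c(O)c1
A3 | direct plan | (2S,3S)-3-[3,4-bis(benzyloxy)phenyl]-2-(hydroxymethyl)-2,3-dihydro-1,4-benzodioxine-6-carbaldehyde | O=Cc1ccc2c(c1)O[C@@H](c1ccc(OCc3ccccc3)c(OCc3ccccc3)c1)[C@H](CO)O2
A4 | direct plan | (2R,3R)-3-[(2S,3S)-3-[3,4-bis(benzyloxy)phenyl]-2-(hydroxymethyl)-2,3-dihydro-1,4-benzodioxin-6-yl]-2-(hydroxymethyl)-2,3-dihydro-1,4-benzodioxine-6-carbaldehyde | O=Cc1ccc2c(c1)O[C@H](c1ccc3c(c1)O[C@@H](c1ccc(OCc4ccccc4)c(OCc4ccccc4)c1)[C@H](CO)O3)[C@@H](CO)O2
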